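## Structural features

The target is a 2-arylbenzofuran. Ring A (the benzo ring, C3a to C7a) and ring B (the furan) make up the benzofuran, and C2 of ring B is joined by one biaryl bond to C5' of a 2,2-dimethylchroman built from aromatic ring C and dihydropyran ring D. Ring A is a resorcinol with hydroxyls on C4 and C6, hydrogen on C5 and a 2-methylbut-3-en-2-yl (tert-allyl) group on C7, so C7 carries a quaternary benzylic carbon wedged between the C6 oxygen and the furan oxygen on C7a. Ring C is a second resorcinol: its C8a' oxygen is tied into ring D, its C7' hydroxyl is free, and the biaryl bond lies ortho to the ring D carbon C4a'. The molecule has no stereocentre, so no two stereocentres are adjacent and nothing has to be controlled in that respect. The fragile elements are the tert-allyl group beside a free phenol (acid can close it to a dihydrofuran, heat can isomerise it), the three electron-rich phenols (oxidation, over-alkylation) and the furan. The real difficulty is regiochemical: O4 must be told apart from O6, the tert-alkyl group must go to C7 and not C5, and ring D must be fused on the side of ring C next to the biaryl bond. The key step uses the 4,6-dioxygenated, 5-unsubstituted pattern of ring A fused to the furan at C3a–C7a, which is what a 2-furylketene and an oxygen-substituted ethyne deliver.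

## Logic of the disconnections

28 to 27: the two O–CH2 acetal bonds on O4 and O7' are cut. The phenols cannot be free during O6 alkylation or ketene chemistry, and two identical acid-labile groups cost one final step. The gain is that 27 has only O6 free. The demand is an acid mild enough for the tert-allyl group beside the C6 hydroxyl.

27 to 25: the bond from C7 to the quaternary carbon is cut and the allyl unit returns, transposed, to O6. A quaternary benzylic carbon between two substituted ring carbons is hard to form intermolecularly; a [3,3] shift delivers it intramolecularly with the required allyl inversion. The gain is that the quaternary carbon becomes a primary allyl ether. The demand is migration to C7 and not C5, under conditions that spare the product.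

25 to 22 and 23, then 22 to 21: the O6–CH2 bond is cut, and the silyl group on O6 and the MOM group on O4 are traced back to a free O4–H. O6 must be the only oxygen nucleophile when 23 is added. The gain is 21, in which the two ring A oxygens are already different. The demand is that ring A be made with O4 and O6 distinguished from the start.

21 to 13 and 16: the bonds C7a–C7, C6–C7, C4–C5 and C3a–C4 are cut, which removes ring A. 13 supplies ring B, C7 (its diazo carbon) and C4 (its carbonyl carbon); 16 supplies C5 and C6 with O6 already silylated. One step then gives ring A with the correct oxygen pattern, the O4/O6 differentiation and the aryl group in place. The gain is a 2,5-disubstituted furan and a two-carbon alkyne. The demand is a regiocontrolled [2+2] addition, closure onto furan C3, and tolerance of the MOM ether and the aryl ring.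

16 to 14: the O–Si and C–O bonds are cut. This reduces 16, which is not relied on as a catalogue item, to a commodity gas. The demand is O-silylation of an ynolate, not C-silylation.

13 to 11: the C=N bond at the ketone alpha carbon is cut, leaving a methyl ketone. This avoids an acid chloride (HCl against the MOM ether) and diazomethane. The gain is a stable ketone with one kind of alpha hydrogen. The demand is clean mono-activation of that methyl group.

11 to 8 and 9: the biaryl bond between furan C5 and C5' is cut. It is the only bond joining the two halves, and both partners are simple bromides. The demand is cross-coupling at a carbon with one ortho alkyl substituent.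

8 to 7 to 5: the MOM O–CH2 bond is cut, then the ring D bond O1'–C2' and the C4'–H bond (C4' regains a hydroxyl). With the side chain already ortho to one hydroxyl only, ring D can close in one direction only. The gain is an open-chain benzylic alcohol. The demand is deoxygenation and Markovnikov ring closure without reduction of the alkene.

5 to 3 and 4, then 3 to 1: the C3'–C4' bond is cut, then the C4a'–C4' bond (a formyl group). Formylation of a resorcinol goes para to one hydroxyl and ortho to the other, and the two such positions of 1 are equivalent and both next to bromine. A direct alkylation of 1 with a five-carbon cation would divide between this position and the one between the hydroxyls. The gain is commercial 1 and 4. The demand is a carbonyl addition that tolerates free phenols.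

## Other disconnections considered

Alternative 1: The cut removes in one operation the biaryl bond C2–C5' and the bond C4a'–C4' that holds the ring D side chain.
- Forward step: A2 would be metalated at C2, moved to magnesium, and added to the aryne released from A1 by iodine–magnesium exchange with i-PrMgCl. The aryl group should enter at the aryne carbon remote from the adjacent MOM-oxy group. The arylmagnesium left beside that group would be prenylated through copper (CuBr·SMe2, prenyl bromide) to give A3.
- In its favour: both ortho substituents of ring C are placed regiospecifically in one flask, and ring D can later close only onto the single oxygen ortho to the prenyl group. This settles in one step the ring D regiochemistry that takes steps 1 to 3 of the chosen route; here the alternative is better.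
- Against it: the step does nothing for ring A, so A2 must already hold the C7 quaternary carbon and the O4/O6 pattern. The closing acid treatment would have to form ring D and remove four MOM groups while sparing the tert-allyl group beside the C6 hydroxyl, a harsher version of the demand of step 12. i-PrMgCl may itself add to the aryne.
- Comparison: both plans are convergent and about equal in length once A2 is counted. The aryne route is a polar three-component sequence whose regiochemistry rests on an inductive effect and on excess organometallic; the benzannulation is a pericyclic cascade whose regiochemistry follows from ketene and ynol ether polarity. The chosen plan builds a ring with differentiated oxygens; alternative 1 builds no ring.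

Alternative 2: The cut is the benzofuran bond C3a–C3, read as the result of a 1,2-aryl shift; ring B is traced back to the pyranone ring of flavanone A4.
- Forward step: A4 would be converted by trimethyl orthoformate into its enol ether, PhI(OH)OTs would place a trivalent iodine group on C3, and ring A would migrate from C4 to C3 as PhI leaves, giving the trans ester A5. Hydrolysis, decarboxylation and dehydrogenation would still be needed.
- In its favour: A4 should come from a chalcone by aldol condensation and oxa-Michael closure, without a diazo compound or a lamp. In operational simplicity and scalability of the key step the alternative is better, and in convergence it is equal.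
- Against it: one carbon is brought in and then excised, three further operations follow the key step, and two stereocentres are made and erased. The electron-rich rings, the MOM acetals (sulfonic acid is released) and the terminal alkene of the tert-allyl group would all face an electrophilic oxidant. The tert-allyl group has to be installed before the flavanone, whose closure must then choose between two ortho hydroxyls.
- Comparison: the chosen plan forms ring A before any alkene exists and needs no excision, so it is better in chemoselectivity and step economy after the key step. Mechanistically, a cationic aryl shift is set against a neutral electrocyclic cascade.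

Alternative 3: The cut is made at the quaternary carbon on C7, whose bonds to one methyl group and to the vinyl group are formed from a 7-acetyl group.
- Forward step: in A6, MeMgBr would add to the ketone, the new alkoxide would take the Boc group from O6, and the phenoxide would expel tert-butyl carbonate to give the ortho-quinone methide A7. Vinylmagnesium bromide would add to its exocyclic carbon to give A8, which is the same compound as 27.
- In its favour: the site of the tert-allyl group is fixed by the site of the acetyl group, so the C7/C5 question of step 11 does not arise; on positional certainty the alternative is better. The product forms as a magnesium phenoxide under basic conditions, which avoids acid- and heat-induced follow-up reactions. Because A8 equals 27, it could replace steps 10 and 11 without touching the rest.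
- Against it: A7 carries two methyl groups on the exocyclic carbon and can tautomerise by a 1,5-hydrogen shift to an isopropenyl phenol, in competition with an addition that must build a quaternary centre. A6 needs an acetyl group on C7 and a carbonate on O6; the acylation has its own regiochemical question (C7, C5 or furan C3) and adds at least two steps.
- Comparison: both plans assemble the same carbon on C7, one from a carbonyl group by a polar cascade through a reactive intermediate, the other by a concerted allyl transposition. The chosen plan is shorter by one or two steps; the alternative is equal or better in positional certainty.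

Key step: step 8

Remarks on the chemistry:
- The connectivity of 13, 16 and 21 was re-derived from the mechanism (diazo carbon becomes C7, ketone carbon C4, the alkyne carbons C5 and C6, silyloxy on C6, hydroxyl on C4); no correction was needed.
- Two design changes serve the precursor. The diazo ketone is reached by diazo transfer to a methyl ketone, not by acylating diazomethane. Ring D is grown from a formyl group so that its position is not left to a Friedel–Crafts alkylation.
- Assumption: 1, 4, 9, 14 and 23 are catalogue chemicals; 16 is not assumed to be one and is made in step 7.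
- The target has no stereocentre; the stereocentres of 5, 18, 20 and 26 are racemic and disappear in the same or the next step.

## Route

Step 1
Reactants: 1 5-bromoresorcinol (5-bromobenzene-1,3-diol)
Product: 3 2-bromo-4,6-dihydroxybenzaldehyde, via aryl iminium chloride 2 (not isolated)
Conditions: POCl3, DMF, MeCN, 0 °C to rt; then H2O, 50 °C
Reagents that add atoms: N,N-dimethylformamide, CN(C)C=O (formyl carbon); water, O (carbonyl oxygen)
Why: Vilsmeier–Haack formylation; the chloroiminium ion attacks a resorcinol para to one hydroxyl and ortho to the other and not between them, the two such positions of 1 are equivalent and both lie next to bromine, and water hydrolyses iminium salt 2 to aldehyde 3.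

Step 2
Reactants: 3 2-bromo-4,6-dihydroxybenzaldehyde; 4 3-bromo-2-methylprop-1-ene
Product: 5 racemic 1-(2-bromo-4,6-dihydroxyphenyl)-3-methylbut-3-en-1-ol
Conditions: Zn dust, THF/sat. aq NH4Cl, 0 °C to rt; crude product used at once
Reagents that add atoms: none
Why: Barbier allylation; the allylic zinc reagent formed on the metal adds to the aldehyde faster than it is protonated, so the free phenols need no protection and the aryl bromide is untouched; the carbinol centre forms racemic and is removed in step 3.

Step 3
Reactants: 5 racemic 1-(2-bromo-4,6-dihydroxyphenyl)-3-methylbut-3-en-1-ol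
Product: 7 5-bromo-2,2-dimethylchroman-7-ol, via alkenyl resorcinol 6 (not isolated)
Conditions: Et3SiH (1.2 equiv), CF3CO2H, CH2Cl2, −20 °C to rt
Reagents that add atoms: none
Why: Ionic hydrogenation then acid-catalysed Markovnikov hydroalkoxylation; the benzylic cation stabilised by the ortho and para hydroxyls takes hydride from the silane to give 6, whose alkene is protonated to a tertiary cation that only the ortho hydroxyl can reach through a six-membered ring; the small excess of silane keeps alkene reduction from competing.

Step 4
Reactants: 7 5-bromo-2,2-dimethylchroman-7-ol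
Product: 8 5-bromo-7-(methoxymethoxy)-2,2-dimethylchroman
Conditions: MOMCl, i-Pr2NEt, CH2Cl2, 0 °C to rt
Reagents that add atoms: chloromethyl methyl ether (MOMCl), COCCl
Why: Standard MOM etherification of a phenol; the acetal is stable to the basic, organometallic and photochemical steps ahead and leaves at the end together with the second MOM group.

Step 5
Reactants: 8 5-bromo-7-(methoxymethoxy)-2,2-dimethylchroman; 9 1-(5-bromofuran-2-yl)ethanone
Product: 11 1-{5-[7-(methoxymethoxy)-2,2-dimethylchroman-5-yl]furan-2-yl}ethanone, via pinacol boronate 10 (not isolated)
Conditions: B2pin2 (1.05 equiv), PdCl2(dppf) (5 mol %; dppf = 1,1'-bis(diphenylphosphino)ferrocene), KOAc, 1,4-dioxane, 90 °C; then 9, aq K3PO4, 90 °C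
Reagents that add atoms: none
Why: Miyaura borylation followed in the same flask by Suzuki–Miyaura coupling; the electron-poor bromofuran 9 undergoes oxidative addition readily, the single ortho alkyl group of 10 is tolerated, and the acetyl and MOM groups are inert to aqueous phosphate.

Step 6
Reactants: 11 1-{5-[7-(methoxymethoxy)-2,2-dimethylchroman-5-yl]furan-2-yl}ethanone
Product: 13 2-diazo-1-{5-[7-(methoxymethoxy)-2,2-dimethylchroman-5-yl]furan-2-yl}ethanone, via trifluoromethyl diketone 12 (not isolated)
Conditions: LiN(SiMe3)2, THF, −78 °C; CF3CO2CH2CF3; aq HCl work-up; then MsN3, Et3N, H2O, MeCN, rt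
Reagents that add atoms: methanesulfonyl azide (MsN3), CS(=O)(=O)N=[N+]=[N-]
Why: Detrifluoroacetylative diazo transfer (a Regitz-type transfer); the lithium enolate of the only enolisable site is acylated to diketone 12, whose activated methylene takes the diazo group from the sulfonyl azide with loss of the trifluoroacetyl group; no acid chloride and no diazomethane are needed, so the MOM ether never meets HCl under anhydrous conditions.

Step 7
Reactants: 14 acetylene (ethyne)
Product: 16 (triisopropylsilyloxy)ethyne, via lithium ethynolate 15 (not isolated)
Conditions: n-BuLi, THF, −78 °C; t-BuOOLi (from t-BuOOH and LiN(SiMe3)2), −78 to 0 °C; i-Pr3SiOTf, −78 °C to rt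
Reagents that add atoms: lithium tert-butyl peroxide, [Li+].[O-]OC(C)(C)C; triisopropylsilyl trifluoromethanesulfonate, CC(C)[Si](OS(=O)(=O)C(F)(F)F)(C(C)C)C(C)C
Why: Oxidation of a lithium acetylide to the lithium ynolate by lithium tert-butyl peroxide and O-silylation with a bulky silyl triflate, the usual way to triisopropylsilyl ynol ethers from terminal alkynes, applied here to acetylene itself; the bulky silicon group goes to oxygen and slows the 1,3-shift to a silylketene.

Step 8
Reactants: 13 2-diazo-1-{5-[7-(methoxymethoxy)-2,2-dimethylchroman-5-yl]furan-2-yl}ethanone; 16 (triisopropylsilyloxy)ethyne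
Product: 21 2-[7-(methoxymethoxy)-2,2-dimethylchroman-5-yl]-6-(triisopropylsilyloxy)benzofuran-4-ol, via furylketene 17 (not isolated), via siloxycyclobutenone 18 (not isolated), via dienylketene 19 (not isolated), via cyclohexadienone tautomer 20 (not isolated)
Conditions: 16 (2.5 equiv), degassed ClCH2CH2Cl, hν (300 nm), rt; then 80 °C
Reagents that add atoms: none
Why: Danheiser benzannulation in its photochemical Wolff variant, a reaction type established for heteroaryl diazo ketones. Light expels N2 from 13 and the furyl group migrates to the carbene carbon, giving furylketene 17. The electrophilic ketene carbon bonds to the nucleophilic unsubstituted carbon of 16 and the ketene alpha carbon to the oxygen-bearing carbon, so the [2+2] adduct is cyclobutenone 18 with the silyloxy group on C3; this polarity match fixes silyloxy at C6, hydroxyl at C4 and hydrogen at C5 and C7. Four-electron conrotatory opening of 18 gives dienylketene 19, and ring A closes by thermal six-electron disrotatory electrocyclisation of the ketene carbon onto furan C3, the only ring position within reach of a ketene chain attached to C2. Tautomerisation of dienone 20 restores aromaticity and gives phenol 21. No stereocentre is left, those of 18 and 20 being transient. The selectivity needed is capture of 17 by the alkyne faster than by the product phenol, which the excess of the strongly ketenophilic 16 secures; the aryl ring and the MOM ether are spectators.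

Step 9
Reactants: 21 2-[7-(methoxymethoxy)-2,2-dimethylchroman-5-yl]-6-(triisopropylsilyloxy)benzofuran-4-ol
Product: 22 4-(methoxymethoxy)-2-[7-(methoxymethoxy)-2,2-dimethylchroman-5-yl]-6-(triisopropylsilyloxy)benzofuran
Conditions: MOMCl, i-Pr2NEt, CH2Cl2, 0 °C to rt
Reagents that add atoms: chloromethyl methyl ether (MOMCl), COCCl
Why: MOM etherification of the free C4 phenol; the aryl silyl ether is stable to the amine base, so O4 and O6 stay differentiated.

Step 10
Reactants: 22 4-(methoxymethoxy)-2-[7-(methoxymethoxy)-2,2-dimethylchroman-5-yl]-6-(triisopropylsilyloxy)benzofuran; 23 1-bromo-3-methylbut-2-ene (prenyl bromide)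
Product: 25 4-(methoxymethoxy)-2-[7-(methoxymethoxy)-2,2-dimethylchroman-5-yl]-6-(3-methylbut-2-enyloxy)benzofuran, via cesium phenoxide 24 (not isolated)
Conditions: CsF (3 equiv), 23 (1.5 equiv), DMF, rt
Reagents that add atoms: none
Why: Fluoride cleaves the aryl silyl ether and the cesium phenoxide 24 is alkylated in the same flask (Williamson ether synthesis); a phenoxide in DMF reacts at oxygen with a primary allylic bromide, and O6 is the only free oxygen.

Step 11
Reactants: 25 4-(methoxymethoxy)-2-[7-(methoxymethoxy)-2,2-dimethylchroman-5-yl]-6-(3-methylbut-2-enyloxy)benzofuran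
Product: 27 4-(methoxymethoxy)-2-[7-(methoxymethoxy)-2,2-dimethylchroman-5-yl]-7-(2-methylbut-3-en-2-yl)benzofuran-6-ol, via ortho-dienone 26 (not isolated)
Conditions: Eu(fod)3 (10 mol %; fod = 6,6,7,7,8,8,8-heptafluoro-2,2-dimethyloctane-3,5-dionate), NaHCO3, CHCl3, 60 °C
Reagents that add atoms: none
Why: Aromatic Claisen rearrangement, a [3,3] shift with allyl inversion that gives dienone 26 and, after tautomerisation, the tert-allyl phenol 27; C7 should be preferred over C5 because the C6–C7 bond of a benzofuran has the higher double-bond character (as C1 of a 2-naphthyl ether), and the europium Lewis acid lowers the temperature so that abnormal Claisen isomerisation and ring closure of the product are avoided.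

Step 12
Reactants: 27 4-(methoxymethoxy)-2-[7-(methoxymethoxy)-2,2-dimethylchroman-5-yl]-7-(2-methylbut-3-en-2-yl)benzofuran-6-ol
Product: 28 2-(7-hydroxy-2,2-dimethylchroman-5-yl)-7-(2-methylbut-3-en-2-yl)benzofuran-4,6-diol (CNP0300714.0)
Conditions: 2 M aq HCl, MeOH, 40 °C, under argon
Reagents that add atoms: none
Why: Acid-catalysed acetal exchange with methanol removes both MOM groups; dilute acid and mild warming are chosen because a tert-allyl group beside a phenol tolerates such conditions, whereas strong acid would add the hydroxyl to the alkene.

## Compound list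

1 | 5-bromoresorcinol (5-bromobenzene-1,3-diol) | Oc1cc(O)cc(Br)c1 | starting material
2 | [(2-bromo-4,6-dihydroxyphenyl)methylidene]dimethylammonium chloride | C[N+](C)=Cc1c(O)cc(O)cc1Br.[Cl-] | intermediate (not isolated)
3 | 2-bromo-4,6-dihydroxybenzaldehyde | O=Cc1c(O)cc(O)cc1Br | intermediate
4 | 3-bromo-2-methylprop-1-ene | C=C(C)CBr | starting material
5 | racemic 1-(2-bromo-4,6-dihydroxyphenyl)-3-methylbut-3-en-1-ol | C=C(C)CC(O)c1c(O)cc(O)cc1Br | intermediate
6 | 5-bromo-4-(3-methylbut-3-en-1-yl)benzene-1,3-diol | C=C(C)CCc1c(O)cc(O)cc1Br | intermediate (not isolated)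
7 | 5-bromo-2,2-dimethylchroman-7-ol | CC1(C)CCc2c(Br)cc(O)cc2O1 | intermediate
8 | 5-bromo-7-(methoxymethoxy)-2,2-dimethylchroman | COCOc1cc(Br)c2CCC(C)(C)Oc2c1 | intermediate
9 | 1-(5-bromofuran-2-yl)ethanone | CC(=O)c1ccc(Br)o1 | starting material
10 | 2-[7-(methoxymethoxy)-2,2-dimethylchroman-5-yl]-4,4,5,5-tetramethyl-1,3,2-dioxaborolane | COCOc1cc(B2OC(C)(C)C(C)(C)O2)c2CCC(C)(C)Oc2c1 | intermediate (not isolated)
11 | 1-{5-[7-(methoxymethoxy)-2,2-dimethylchroman-5-yl]furan-2-yl}ethanone | CC(=O)c1ccc(-c2cc(OCOC)cc3c2CCC(C)(C)O3)o1 | intermediate
12 | 4,4,4-trifluoro-1-{5-[7-(methoxymethoxy)-2,2-dimethylchroman-5-yl]furan-2-yl}butane-1,3-dione | O=C(CC(=O)C(F)(F)F)c1ccc(-c2cc(OCOC)cc3c2CCC(C)(C)O3)o1 | intermediate (not isolated)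
13 | 2-diazo-1-{5-[7-(methoxymethoxy)-2,2-dimethylchroman-5-yl]furan-2-yl}ethanone | [N-]=[N+]=CC(=O)c1ccc(-c2cc(OCOC)cc3c2CCC(C)(C)O3)o1 | intermediate
14 | acetylene (ethyne) | C#C | starting material
15 | lithium ethynolate | [Li+].[O-]C#C | intermediate (not isolated)
16 | (triisopropylsilyloxy)ethyne | C#CO[Si](C(C)C)(C(C)C)C(C)C | intermediate
17 | 2-{5-[7-(methoxymethoxy)-2,2-dimethylchroman-5-yl]furan-2-yl}ethen-1-one (furylketene) | O=C=Cc1ccc(-c2cc(OCOC)cc3c2CCC(C)(C)O3)o1 | intermediate (not isolated)
18 | racemic 4-{5-[7-(methoxymethoxy)-2,2-dimethylchroman-5-yl]furan-2-yl}-3-(triisopropylsilyloxy)cyclobut-2-en-1-one | O=C1C=C(O[Si](C(C)C)(C(C)C)C(C)C)C1c1ccc(-c2cc(OCOC)cc3c2CCC(C)(C)O3)o1 | intermediate (not isolated)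
19 | (3E)-4-{5-[7-(methoxymethoxy)-2,2-dimethylchroman-5-yl]furan-2-yl}-3-(triisopropylsilyloxy)buta-1,3-dien-1-one | O=C=C/C(O[Si](C(C)C)(C(C)C)C(C)C)=C\c1ccc(-c2cc(OCOC)cc3c2CCC(C)(C)O3)o1 | intermediate (not isolated)
20 | racemic 2-[7-(methoxymethoxy)-2,2-dimethylchroman-5-yl]-6-(triisopropylsilyloxy)-3aH-benzofuran-4-one | O=C1C=C(O[Si](C(C)C)(C(C)C)C(C)C)C=C2OC(-c3cc(OCOC)cc4c3CCC(C)(C)O4)=CC12 | intermediate (not isolated)
21 | 2-[7-(methoxymethoxy)-2,2-dimethylchroman-5-yl]-6-(triisopropylsilyloxy)benzofuran-4-ol | Oc1cc(O[Si](C(C)C)(C(C)C)C(C)C)cc2oc(-c3cc(OCOC)cc4c3CCC(C)(C)O4)cc12 | intermediate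
22 | 4-(methoxymethoxy)-2-[7-(methoxymethoxy)-2,2-dimethylchroman-5-yl]-6-(triisopropylsilyloxy)benzofuran | COCOc1cc(O[Si](C(C)C)(C(C)C)C(C)C)cc2oc(-c3cc(OCOC)cc4c3CCC(C)(C)O4)cc12 | intermediate
23 | 1-bromo-3-methylbut-2-ene (prenyl bromide) | CC(C)=CCBr | starting material
24 | cesium 4-(methoxymethoxy)-2-[7-(methoxymethoxy)-2,2-dimethylchroman-5-yl]benzofuran-6-olate | [Cs+].[O-]c1cc(OCOC)c2cc(-c3cc(OCOC)cc4c3CCC(C)(C)O4)oc2c1 | intermediate (not isolated)
25 | 4-(methoxymethoxy)-2-[7-(methoxymethoxy)-2,2-dimethylchroman-5-yl]-6-(3-methylbut-2-enyloxy)benzofuran | COCOc1cc(OCC=C(C)C)cc2oc(-c3cc(OCOC)cc4c3CCC(C)(C)O4)cc12 | intermediate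
26 | racemic 4-(methoxymethoxy)-2-[7-(methoxymethoxy)-2,2-dimethylchroman-5-yl]-7-(2-methylbut-3-en-2-yl)-7H-benzofuran-6-one | C=CC(C)(C)C1C(=O)C=C(OCOC)c2cc(-c3cc(OCOC)cc4c3CCC(C)(C)O4)oc12 | intermediate (not isolated)
27 | 4-(methoxymethoxy)-2-[7-(methoxymethoxy)-2,2-dimethylchroman-5-yl]-7-(2-methylbut-3-en-2-yl)benzofuran-6-ol | C=CC(C)(C)c1c(O)cc(OCOC)c2cc(-c3cc(OCOC)cc4c3CCC(C)(C)O4)oc12 | intermediate
28 | 2-(7-hydroxy-2,2-dimethylchroman-5-yl)-7-(2-methylbut-3-en-2-yl)benzofuran-4,6-diol (achiral) | C=CC(C)(C)c1c(O)cc(O)c2cc(-c3cc(O)cc4c3CCC(C)(C)O4)oc12 | target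

## Step count and least certain steps

Total: 12 steps. Longest linear sequence: 11 steps (steps 1 to 6 and 8 to 12); step 7 prepares the second component of the key step.

**Step 8 (key step).**
- What may go wrong: light absorption by the aryl furyl ketone chromophore and by the product could slow the Wolff rearrangement and cause secondary photoreactions; the product phenol could capture the ketene if the [2+2] addition lags; silicon could shift from oxygen to carbon in 16 during the thermal stage.
- Fallback, from 13 back to 21 without light: Wolff rearrangement of 13 with PhCO2Ag and Et3N in aqueous dioxane (Arndt–Eistert conditions) should give {5-[7-(methoxymethoxy)-2,2-dimethylchroman-5-yl]furan-2-yl}acetic acid F1. 1-Chloro-N,N,2-trimethylprop-1-en-1-amine converts it under neutral conditions into {5-[7-(methoxymethoxy)-2,2-dimethylchroman-5-yl]furan-2-yl}acetyl chloride F2. Dehydrochlorination of F2 with Et3N in the presence of 16 generates the same ketene 17 in the dark, and warming to 80 °C carries it through 18, 19 and 20 to 21. This is the known arylketene-plus-ynol-ether route to phenols.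

**Step 7.**
- What may go wrong: disproportionation of monolithium acetylide before it is oxidised, competing C-silylation of the ynolate, loss of the volatile product on isolation, and slow oxygen-to-carbon silyl shift on storage.
- Fallback, from 13 back to 25, replacing the silyl ynol ether by an alkyl ynol ether: benzyl alcohol, KH and trichloroethylene give benzyl (E)-1,2-dichlorovinyl ether F3; n-BuLi then methanol give benzyloxyethyne F4. Benzannulation of 13 with F4 under the conditions of step 8 should give 6-(benzyloxy)-2-[7-(methoxymethoxy)-2,2-dimethylchroman-5-yl]benzofuran-4-ol F5. MOMCl and i-Pr2NEt give 6-(benzyloxy)-4-(methoxymethoxy)-2-[7-(methoxymethoxy)-2,2-dimethylchroman-5-yl]benzofuran F6. Hydrogenolysis (H2, Pd/C, ethyl acetate) gives 4-(methoxymethoxy)-2-[7-(methoxymethoxy)-2,2-dimethylchroman-5-yl]benzofuran-6-ol F7. K2CO3 and 23 in DMF then give 25.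

**Step 3.**
- What may go wrong: intermolecular Friedel–Crafts capture of the benzylic cation by a second electron-rich ring (oligomerisation), or reduction of the alkene before ring D closes.
- Fallback, from 1 back to 7: acid-mediated condensation of 1 with 2-methylbut-3-en-2-ol (BF3·OEt2, dioxane, rt), a Friedel–Crafts prenylation followed by ring closure. It reaches 7 in one step but requires chromatographic separation from the regioisomeric chroman that arises from attack between the hydroxyls. It makes no compound outside the list (entry F0).

**Step 11.**
- What may go wrong: insufficient selectivity between C7 and C5, Lewis-acid erosion of a MOM group, or follow-up reaction of the product (addition of the C6 hydroxyl to the alkene, abnormal Claisen isomerisation).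
- Fallback, from 21 back to 27, placing the group by cross-coupling: N-iodosuccinimide should iodinate 21 para to the free C4 hydroxyl to give 7-iodo-2-[7-(methoxymethoxy)-2,2-dimethylchroman-5-yl]-6-(triisopropylsilyloxy)benzofuran-4-ol F8. MOMCl and i-Pr2NEt give 7-iodo-4-(methoxymethoxy)-2-[7-(methoxymethoxy)-2,2-dimethylchroman-5-yl]-6-(triisopropylsilyloxy)benzofuran F9. Palladium-catalysed Suzuki–Miyaura coupling with 3-methylbut-2-enylboronic acid pinacol ester, under biarylphosphine ligand control for bond formation through the gamma carbon of the allyl unit (K3PO4, aqueous THF), gives 4-(methoxymethoxy)-2-[7-(methoxymethoxy)-2,2-dimethylchroman-5-yl]-7-(2-methylbut-3-en-2-yl)-6-(triisopropylsilyloxy)benzofuran F10. Bu4NF in THF then gives 27. The coupling builds a quaternary carbon at a doubly ortho-substituted position and would itself be demanding.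

**Step 12.**
- What may go wrong: acid-catalysed addition of the C6 hydroxyl to the neighbouring vinyl group, or incomplete cleavage of the second MOM group under conditions mild enough to prevent that.
- Fallback, from 25 back to 28, with the order of the last two operations reversed: the same dilute acid is applied to 25, which has no phenol next to an alkene, to give 2-(7-hydroxy-2,2-dimethylchroman-5-yl)-6-(3-methylbut-2-enyloxy)benzofuran-4-ol F11. The Claisen rearrangement with Eu(fod)3 is then run on F11 as the final step, so that 28 is formed under near-neutral conditions and never meets acid.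

## Further compounds

F1 | step 8 | {5-[7-(methoxymethoxy)-2,2-dimethylchroman-5-yl]furan-2-yl}acetic acid | OC(=O)Cc1ccc(-c2cc(OCOC)cc3c2CCC(C)(C)O3)o1
F2 | step 8 | {5-[7-(methoxymethoxy)-2,2-dimethylchroman-5-yl]furan-2-yl}acetyl chloride | ClC(=O)Cc1ccc(-c2cc(OCOC)cc3c2CCC(C)(C)O3)o1
F3 | step 7 | benzyl (E)-1,2-dichlorovinyl ether | Cl/C=C(/Cl)OCc1ccccc1
F4 | step 7 | benzyloxyethyne | C#COCc1ccccc1
F5 | step 7 | 6-(benzyloxy)-2-[7-(methoxymethoxy)-2,2-dimethylchroman-5-yl]benzofuran-4-ol | Oc1cc(OCc2ccccc2)cc2oc(-c3cc(OCOC)cc4c3CCC(C)(C)O4)cc12
F6 | step 7 | 6-(benzyloxy)-4-(methoxymethoxy)-2-[7-(methoxymethoxy)-2,2-dimethylchroman-5-yl]benzofuran | COCOc1cc(OCc2ccccc2)cc2oc(-c3cc(OCOC)cc4c3CCC(C)(C)O4)cc12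
F7 | step 7 | 4-(methoxymethoxy)-2-[7-(methoxymethoxy)-2,2-dimethylchroman-5-yl]benzofuran-6-ol | COCOc1cc(O)cc2oc(-c3cc(OCOC)cc4c3CCC(C)(C)O4)cc12
F0 | step 3 | none | none
F8 | step 11 | 7-iodo-2-[7-(methoxymethoxy)-2,2-dimethylchroman-5-yl]-6-(triisopropylsilyloxy)benzofuran-4-ol | Oc1cc(O[Si](C(C)C)(C(C)C)C(C)C)c(I)c2oc(-c3cc(OCOC)cc4c3CCC(C)(C)O4)cc12
F9 | step 11 | 7-iodo-4-(methoxymethoxy)-2-[7-(methoxymethoxy)-2,2-dimethylchroman-5-yl]-6-(triisopropylsilyloxy)benzofuran | COCOc1cc(O[Si](C(C)C)(C(C)C)C(C)C)c(I)c2oc(-c3cc(OCOC)cc4c3CCC(C)(C)O4)cc12
F10 | step 11 | 4-(methoxymethoxy)-2-[7-(methoxymethoxy)-2,2-dimethylchroman-5-yl]-7-(2-methylbut-3-en-2-yl)-6-(triisopropylsilyloxy)benzofuran | C=CC(C)(C)c1c(O[Si](C(C)C)(C(C)C)C(C)C)cc(OCOC)c2cc(-c3cc(OCOC)cc4c3CCC(C)(C)O4)oc12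
F11 | step 12 | 2-(7-hydroxy-2,2-dimethylchroman-5-yl)-6-(3-methylbut-2-enyloxy)benzofuran-4-ol | CC(C)=CCOc1cc(O)c2cc(-c3cc(O)cc4c3CCC(C)(C)O4)oc2c1
A1 | alternative 1 | 1-bromo-2-iodo-3,5-bis(methoxymethoxy)benzene | COCOc1cc(Br)c(I)c(OCOC)c1
A2 | alternative 1 | 4,6-bis(methoxymethoxy)-7-(2-methylbut-3-en-2-yl)benzofuran | C=CC(C)(C)c1c(OCOC)cc(OCOC)c2ccoc12
A3 | alternative 1 | 2-[3,5-bis(methoxymethoxy)-2-(3-methylbut-2-enyl)phenyl]-4,6-bis(methoxymethoxy)-7-(2-methylbut-3-en-2-yl)benzofuran | C=CC(C)(C)c1c(OCOC)cc(OCOC)c2cc(-c3cc(OCOC)cc(OCOC)c3CC=C(C)C)oc12
A4 | alternative 2 | racemic 5,7-bis(methoxymethoxy)-2-[7-(methoxymethoxy)-2,2-dimethylchroman-5-yl]-8-(2-methylbut-3-en-2-yl)chroman-4-one | C=CC(C)(C)c1c(OCOC)cc(OCOC)c2c1OC(c1cc(OCOC)cc3c1CCC(C)(C)O3)CC2=O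
A5 | alternative 2 | racemic methyl trans-4,6-bis(methoxymethoxy)-2-[7-(methoxymethoxy)-2,2-dimethylchroman-5-yl]-7-(2-methylbut-3-en-2-yl)-2,3-dihydrobenzofuran-3-carboxylate (one enantiomer drawn) | C=CC(C)(C)c1c(OCOC)cc(OCOC)c2c1O[C@H](c1cc(OCOC)cc3c1CCC(C)(C)O3)[C@H]2C(=O)OC
A6 | alternative 3 | 7-acetyl-4-(methoxymethoxy)-2-[7-(methoxymethoxy)-2,2-dimethylchroman-5-yl]benzofuran-6-yl tert-butyl carbonate | CC(=O)c1c(OC(=O)OC(C)(C)C)cc(OCOC)c2cc(-c3cc(OCOC)cc4c3CCC(C)(C)O4)oc12
A7 | alternative 3 | 4-(methoxymethoxy)-2-[7-(methoxymethoxy)-2,2-dimethylchroman-5-yl]-7-(propan-2-ylidene)-7H-benzofuran-6-one | CC(C)=C1C(=O)C=C(OCOC)c2cc(-c3cc(OCOC)cc4c3CCC(C)(C)O4)oc12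
A8 | alternative 3 | 4-(methoxymethoxy)-2-[7-(methoxymethoxy)-2,2-dimethylchroman-5-yl]-7-(2-methylbut-3-en-2-yl)benzofuran-6-ol (identical with 27) | C=CC(C)(C)c1c(O)cc(OCOC)c2cc(-c3cc(OCOC)cc4c3CCC(C)(C)O4)oc12
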